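Read from the scheme below, free monomer M, monomer in chains U and quenched substrate V always add up to the monomer charged. So U is the charge less M less V, and we need to reckon just those two.

    protic impurity + free monomer → quenched substrate (k1 = 0.187 /M/s, Ea1 = 52.0 kJ/mol)
    monomer in chains + living end → free monomer + living end, rate k2*[living end] as long as [monomer in chains] is above zero (k2 = 0.998 /s, Ea2 = 68.0 kJ/mol)
    free monomer + initiator → living end + monomer in chains (k3 = 9.54 /M/s, Ea3 = 54.0 kJ/mol)
    free monomer + living end → monomer in chains + living end, rate k4*[living end]*[free monomer] (k4 = 114 /M/s, Ea4 = 38.0 kJ/mol)
    (constants at 50 °C)

in all of them: free monomer 22 mM; protic impurity 22.0 mM; initiator 0.5 mol%; time 3.0 min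
- autumn: temperature 30 °C
- winter: temperature 10 °C
- summer: temperature −10 °C
- noon: temperature 50 °C

- the constants hold at 50 °C; other temperatures follow from the activation energies

* the flask that comes out highest in amount of monomer in chains, in percent of the free monomer charged, or "all alike" when all lie within 1.5 percentage points (autumn / winter / summer / noon / all alike)
* monomer in chains at the end, in percent of the free monomer charged, autumn
* monomer in chains at the end, in percent of the free monomer charged, winter
* monomer in chains at the end, in percent of the free monomer charged, summer
* monomer in chains at the end, in percent of the free monomer charged, noon

Write kp for the propagation constant, kd for the depropagation constant, kq for the quench constant and L for the living end. Leaving aside the small share that initiation adds, chains grow net at kp·L·(M − c), with c = kd/kp. At noon c = 8.75 mM. This is the equilibrium concentration of free monomer, where net chain growth stops, and it is 39.8% of the charge.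

Turn the question round: for noon to top autumn, the chains we reckon for noon must exceed those we reckon for autumn. At noon, with L at its full 0.110 mM, kp·L·t is 2.26, more than one relaxation time, so we set M equal to c. The impurity H then decays pseudo-first-order with constant kq·c. The charge less c is the large term, and the quench is the correction, which gives our estimate for noon chains, 34.7%.

The autumn value of c is lower, 4.19 mM, but there kp·L·t, with L again taken as full, is 0.888, so we reckon the autumn flask short of time rather than held at c. Taking L full from the start, H at its charge, and the quench as acting on the excess above c, we let that excess go at 0.296 /min into chains and 0.0688 /min into quench, and that gives our estimate for autumn, 43.7%.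

By these estimates noon stands 9 percentage points short of the opposite outcome. With L full and depropagation and quench left out, we reckon winter at 26.4% and summer at 8.59%, both less than our autumn estimate. We commit to autumn.

The forecast gives autumn, with 39.4% for autumn, 14.3% for winter, 1.6% for summer and 30.3% for noon, holding that “only the warm flasks get full living ends”.

The simulation gives autumn as highest, with 39.5% in autumn, 15.0% in winter, 1.61% in summer and 30.5% at noon. Noon free monomer read 48.0% of the charge at 1.50 min and 36.2% at 3.00 min, one reading above the equilibrium share 39.8% and one below it. So net growth in the noon flask, with c at 8.75 mM, changed sign between those readings, while its chains read 29.5% and 30.5%.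

Repeat autumn at 55 °C: c there is 10.4 mM, and the same correction gives an estimate of 15.4%. The computed flask holds 18.1% in chains.

The numbers were drawn at random within sensible limits; the run is a simulation.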